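Its constants stand for no real mixture; the rest is arithmetic.

Over a run of 50 s, the catalytic round and self-condensation compete for the same substrate.

    reagent + free catalyst → catalyst intermediate A (k1 = 9620 /M/s)
    catalyst intermediate B → by-product + catalyst intermediate C (k2 = 33.9 /s)
    2 catalyst intermediate A ⇌ resting dimer, settled at all times (K3 = 60000 /M)
    catalyst intermediate C → free catalyst + target (k4 = 6.62 /s)
    substrate + catalyst intermediate A ⇌ catalyst intermediate B (K5 = 1100 /M, k5 = 2890 /M/s)
    2 substrate → self-condensation product (k6 = 5.44 /M/s)

in all of them: free catalyst 85 µM

| flask | substrate | reagent | time | remark |
|---|---|---|---|---|
| Tuesday's | 5.0 mM | 2.50 mM | 50 s | a closed flask charged with all of it at once and left for 50 s |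
| Monday's | 5.0 mM | 2.50 mM |  | one stirred flow tank at steady state, fed with the mixture as stated, mean residence time 50 s |
| Sunday's | 5.0 mM | 2.50 mM (fed, over 25.0 s) | 50 s | all but reagent at the start; reagent goes in evenly over 25.0 s, the run ends at 50 s |
| Saturday's | 5.0 mM (fed, over 25.0 s) | 2.50 mM | 50 s | a stirred flask in which substrate is dosed at a steady rate over 25.0 s without added volume, worked up at 50 s |

- the set-up with the highest amount of target at the outlet or at the end, in percent of the substrate put in ("none" if the first two lie within 2 percentage points) (Tuesday's / Monday's / Sunday's / Saturday's / none)
- amount of target at the outlet or at the end, in percent of the substrate put in, Tuesday's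
- amount of target at the outlet or at the end, in percent of the substrate put in, Monday's
- amount of target at the outlet or at the end, in percent of the substrate put in, Sunday's
- amount of target at the outlet or at the end, in percent of the substrate put in, Saturday's

- in percentages every species weighs as the substrate in it: one self-condensation product counts as two
- where a step has two of a species, its rate is k times that concentration squared, and two are used at each turn
- the stated concentrations are those of everything mixed, before any reaction; amounts are the same in each set-up
- the feed brings no volume worth counting
- run time (Tuesday's): 50 s

- Each turn of the round takes in one reagent and one substrate and releases one target, so the target made over the reagent lost comes to one once the catalyst forms have emptied. Time drops out of that ratio, which gives the bound from above: the target ceiling, the reagent charge over the substrate charge, is 50.0%. Reagent is the limiting reagent, and the charges of Monday's, Sunday's and Saturday's are the same as Tuesday's.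

- The bound from below comes from Tuesday's flask. Self-condensation on its own, second order in c_substrate, leaves 26.9% of the charge after 50 s, and the round lowers c_substrate further, which slows self-condensation. That share stays out of its reach, so a round fast enough to take it makes at least that much target.

- The bound tightens with the opening pace of Tuesday's round. Each turn spends 0.297 s in the working forms, while the resting dimer, outside the working round, holds part of the catalyst. The catalyst balance at the charged concentrations then gives a pseudo-steady turnover of 0.198 mM/s.

- At that pace Tuesday's reagent needs 12.6 s, far longer than the 0.10 s half-life of catalyst intermediate C by its own step. Over that time self-condensation on its own leaves 59.3%, more than the ceiling requires. That pace is reckoned at the charged concentrations, and c_reagent and c_substrate run down in the flask, so the hand stops at a bracket for Tuesday's from 26.9% to 50.0%, leaning to the top.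

- The forecast, opening with “Reagent is the limiting partner”, gives 49.9% for Tuesday's, inside the bracket, with 47% for Monday's, 48.9% for Sunday's, 49.9% for Saturday's and none as the best.

- The simulation gives 50.0% for Tuesday's, 47.1% for Monday's, 49.9% for Sunday's and 50.0% for Saturday's, so the best is none, the first two lying within 2 percentage points. Tuesday's stands at the ceiling, with 0% of its reagent and 14% of its substrate left, while Monday's lies 2.9 points under the ceiling.

- The neighbouring flask is Tuesday's with 1.5 mM of reagent, everything else held. Its ceiling scales to 30.0%, and the flask gives 30.0% of target with 0% of its reagent left. Its substrate left is 22%, and its self-condensation product stands at 47.8% of the substrate charged.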